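## Analysis of the target

Compound 25 is an isoflavan: a chroman (aromatic ring A fused to the saturated oxygen ring C) that carries at C3 a second benzene ring B, itself fused to a 2,2-dimethyl-2H-pyran (ring D) and bearing a free hydroxyl ortho to the C3 attachment. Ring A is a resorcinol nucleus with oxygen on C7 (free phenol) and on C8a (the ring oxygen O1), a 3-methylbut-2-enyl (prenyl) group on C8 between these two oxygens, and hydrogen on C5 and C6. The only stereocentre is C3 (R), a benzylic methine between the C2 and C4 methylene groups; it has no neighbour to relay configuration from, so a reagent must set it, and afterwards it must never sit alpha to a carbonyl group. The sensitive groups are the styrene-like double bond of the chromene, the prenyl double bond next to a phenol (protic acid closes it onto the C7 oxygen) and two electron-rich phenols; together they rule out hydrogenation, hydrogenolysis, strong acid and late oxidants. The hard points are the placement of one prenyl group at C8, the most crowded position of ring A and one that aromatic substitution does not address selectively, and its combination with absolute control at C3 under protecting groups that come off without acid or hydrogen. The strategy reads ring A as a folded chain C5–C6–C7–C8–C8a in which C5 is an aldehyde carbon, C7 a ketone and C8a a carboxyl carbon whose ether oxygen O1 is the ring oxygen of a six-membered lactone that already holds C2, C3, C4 and C4a. On that reading the C4a–C5 bond is an aldol bond, the prenyl group is an alkyl substituent on the central carbon of a 1,3-dicarbonyl unit, and no substitution on an arene is needed.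

## Retrosynthetic reasoning

25 from 24. The last bond cut is the O–Si bond on the ring B oxygen. A triisopropylsilyl ether is chosen because it must survive enolates, a borohydride, carbonate and a silyl Lewis acid, and because it leaves with fluoride, which touches neither alkene nor the ortho-prenyl phenol.

24 from 20. Ring A is opened at C4a–C5 and taken back from the arene to the oxidation pattern of a chain: C5 as a dimethyl acetal, C7 as a ketone, C8=C8a as the enol ether double bond of a vinylogous ester, C4a as a ring methylene. This cut is preferred over any aryl–carbon or aryl–oxygen cut because it removes the regiochemical problem of ring A altogether: the oxygen on C7, the prenyl group on C8 and the hydrogen on C5 are already in place in 20. The forward reaction has to turn the vinylogous ester into its dienol ether (C4a=C8a), join C4a to the ionised acetal carbon C5, and lose both methoxy groups so that aromatisation drives the sequence.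

20 from 18. The enol ether bond O1–C8a is cut, which reveals a 1,3-diketone with a primary hydroxyl five atoms from the C8a carbonyl. Forward, the hydroxyl adds to that carbonyl to give hemiketal 19 and dehydration towards C8 gives the conjugated alkylidene oxane. Tying O1 to C8a as an ether before the acetal is ionised also blocks the route from a free 1,3,5-tricarbonyl equivalent to a pyranone.

18 from 16 and 17. The C8–prenyl bond is cut at the diketone stage. The other order, acylation of the lactone by the enolate of an already prenylated keto acetal, is not defensible: that ketone has two methylene groups of similar acidity, and the enolate on the acetal side expels methoxide. In 16 the central carbon C8 is the only site a weak base ionises, so alkylation with 17 is regiochemically unambiguous.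

16 from 14 and 15. The C8–C8a bond is cut between the lactone carbonyl and the methyl carbon of 15. Kinetic deprotonation of 15 at its methyl group is the reliable regiochemistry for this ketone. The lactone delivers O1, C2, C3, C4, C4a and C8a in one piece, with C3 two atoms away from the nearest acidic position.

14 from 13 and 12. The lactone C–O bond is cut to hydroxy ester 13, whose primary hydroxyl comes from reduction of the acyl oxazolidinone of 12. After this reduction C3 is no longer alpha to a carbonyl and is configurationally safe for the rest of the route.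

12 from 10 and 11. The C3–C4 bond is cut as a Michael addition of the enolate of 10 to acrylate 11. This single step creates the stereocentre and sets the 1,5 relation between the future C2 oxygen and the lactone carbonyl, so no later differentiation of two chain ends is needed. The auxiliary 8 in its (R) form shields one enolate face.

10 from 7 and 8; 7 from 4; 4 from 3; 3 from 1 and 2. The arylacetic acid 7 comes from aldehyde 4 by one-carbon homologation through enol ether 5 and aldehyde 6. The formyl group is worth carrying this far because, in 1, it fixes the regiochemistry of the chromene annulation with 2: the hydroxyl hydrogen-bonded to the formyl group stays free and ends up as the ring B phenol, ortho to the future C3 attachment.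

## Alternatives that were turned down

Alternative 1: Ring C is cut at C3–C4 and O1–C2, so ring A arrives as an ortho-quinone methide and ring B as an aldehyde. In the forward key step a chiral diarylprolinol silyl ether catalyst of the enantiomeric series that leads to R converts aldehyde A1 into its enamine, base releases the quinone methide from sulfone A2, the enamine carbon adds to the exocyclic methylene and the phenoxide closes on the iminium carbon to give lactol A3.
- For it: it is convergent, makes two bonds and the stereocentre in one catalytic operation, and uses ring A as a finished arene.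
- Against it: in A3 the C3 centre is benzylic and alpha to a masked aldehyde (lactol and hydroxy aldehyde equilibrate), so the amine and base that create it can also epimerise it. The C2 hydroxyl must then be removed by ionic reduction under a Lewis acid or by reduction and re-closure, and two methoxymethyl ethers must be cleaved by acid next to a prenyl phenol and a chromene. A2 itself requires regioselective prenylation between two oxygens of an arene, which is the problem the chosen route avoids.
- Comparison: Alternative 1 is stronger in convergence and in using a catalyst instead of a stoichiometric auxiliary. The chosen route offers a C3 centre that is never alpha to a carbonyl after step 7, prenyl placement by enolate chemistry, and an end game that needs only fluoride.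

Alternative 2: Ring C is cut at O1–C2 with an extra hydroxymethyl group on C3; the precursor is the prochiral oxetane A4. In the forward key step a chiral phosphoric acid activates the oxetane and the ring A phenol opens one of the two enantiotopic CH2–O bonds, giving A5 with a quaternary C3.
- For it: the asymmetric step is catalytic, mild and of a well-behaved type for 3,3-disubstituted oxetanes, and the ring closure needs only weak acid.
- Against it: A5 contains a carbon atom that the target lacks. Replacing the C3–CH2OH bond by C3–H means oxidation followed by decarbonylation or decarboxylation at a benzylic quaternary centre; radical or anionic variants pass through a planar intermediate and lose the configuration the catalyst installed, and a stoichiometric rhodium decarbonylation needs heat in the presence of two alkenes. A4 also requires a quaternary carbon bearing both aryl-containing arms, and the methoxymethyl ethers again call for acid.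
- Comparison: Alternative 2 is stronger in that its enantioselection is catalytic. The chosen route builds C3 directly as the tertiary centre that the target has and spends no steps on excising a carbon.

Alternative 3: Ring A is cut at C4a–C5, C6–C7 and C7–C8 and ring C at C4a–C8a, back to the diazo enone A6 with a tethered alkynyl ether. In the forward key step irradiation triggers a Wolff rearrangement (vinyl shift) to a vinylketene, which adds across the alkynyl ether and closes ring C; warming opens the cyclobutenone and a six-electron electrocyclisation closes ring A to give phenol A7.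
- For it: the ring-forming cascade belongs to an established benzannulation class, so on precedent for the key event it is stronger than the chosen strategy. The medium is neutral, the regiochemistry follows from the polarity of the alkynyl ether, C3 is remote, and A7, like 24, is one fluoride deprotection from the target.
- Against it: the 2,2-dimethyl-2H-chromene of ring B is itself photoactive (ring opening to a quinone methide), and both the chromene and the prenyl double bonds are partners for a carbene or a ketene. A6 combines a vinyl diazo ketone and a prenyl-bearing alkynyl ether, two high-energy groups that each cost several steps, so the sequence before the key step is longer than the three enolate steps from 14 to 20.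
- Comparison: Alternative 3 is stronger on precedent and equal on the protecting-group end game. The chosen route offers a non-photochemical key step and a precursor made from simple materials, at the price of a ring closure that has not been shown in this form.

Key step: step 12

Remark on the chemistry: ArB denotes the 2,2-dimethyl-5-(triisopropylsilyloxy)-2H-chromen-6-yl group and all atoms are labelled by the chroman numbering of 25; diketones 16 and 18 are written in the diketo form (their enol and ring-chain tautomers count as the same compounds), and 20 is drawn as the E isomer although either geometry, or a mixture, serves step 12.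

## Route

Step 1
Reactants: 1 2,4-dihydroxybenzaldehyde; 2 3-methylbut-2-enal
Product: 3 5-hydroxy-2,2-dimethyl-2H-chromene-6-carbaldehyde
Conditions: pyridine, 140 °C, sealed vessel
Reagents that add atoms: none
Why: Base-mediated chromene annulation (aldol-type attack of the resorcinol C3 on the enal, dehydration to an ortho-quinone methide, oxa-six-electron electrocyclisation); the hydroxyl hydrogen-bonded to the formyl group stays free, so the other hydroxyl becomes the pyran oxygen and the ring closes between the two oxygens, giving the 5-hydroxy-6-formyl pattern of ring B.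

Step 2
Reactants: 3 5-hydroxy-2,2-dimethyl-2H-chromene-6-carbaldehyde
Product: 4 2,2-dimethyl-5-(triisopropylsilyloxy)-2H-chromene-6-carbaldehyde
Conditions: iPr3SiOTf, 2,6-lutidine, CH2Cl2, 0 → 23 °C
Reagents that add atoms: triisopropylsilyl trifluoromethanesulfonate, CC(C)[Si](C(C)C)(C(C)C)OS(=O)(=O)C(F)(F)F
Why: Silylation of a hindered, chelated phenol needs the silyl triflate; the bulky aryl silyl ether is stable to the ylide, enolates, borohydride, carbonate and Lewis acid of the later steps and leaves with fluoride at the end.

Step 3
Reactants: 4 2,2-dimethyl-5-(triisopropylsilyloxy)-2H-chromene-6-carbaldehyde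
Product: 6 2-(ArB)acetaldehyde, via enol ether 5 (not isolated)
Conditions: Ph3P(CH2OMe)Cl, KN(SiMe3)2, THF, 0 → 23 °C; then 2 M aq HCl, 45 °C
Reagents that add atoms: (methoxymethyl)triphenylphosphonium chloride, COC[P+](c1ccccc1)(c1ccccc1)c1ccccc1.[Cl-]; water, O
Why: Wittig methoxymethylenation followed by hydrolysis of the enol ether is the standard one-carbon homologation of an aryl aldehyde; the enol ether is protonated far more readily than the chromene double bond, and the aryl silyl ether is stable to dilute aqueous acid.

Step 4
Reactants: 6 2-(ArB)acetaldehyde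
Product: 7 2-(ArB)acetic acid
Conditions: NaClO2, NaH2PO4, 2-methyl-2-butene, t-BuOH/H2O, 0 → 23 °C
Reagents that add atoms: sodium chlorite, [Na+].[O-]Cl=O
Why: Pinnick oxidation converts the aldehyde to the acid under buffered conditions, and the alkene scavenger intercepts hypochlorous acid before it can reach the chromene double bond or the electron-rich ring.

Step 5
Reactants: 7 2-(ArB)acetic acid; 8 (4R)-4-benzyl-1,3-oxazolidin-2-one
Product: 10 (4R)-4-benzyl-3-[2-(ArB)acetyl]-1,3-oxazolidin-2-one, via mixed pivalic anhydride 9 (not isolated)
Conditions: t-BuCOCl, Et3N, THF, −20 °C; then 8, n-BuLi, THF, −78 → 0 °C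
Reagents that add atoms: pivaloyl chloride, CC(C)(C)C(=O)Cl (its atoms are found in intermediate 9 only)
Why: N-Acylation of the lithiated oxazolidinone by a mixed anhydride; the nucleophile attacks the less hindered arylacetyl carbonyl of 9 and pivalate leaves.

Step 6
Reactants: 10 (4R)-4-benzyl-3-[2-(ArB)acetyl]-1,3-oxazolidin-2-one; 11 tert-butyl prop-2-enoate
Product: 12 tert-butyl (4R)-5-[(4R)-4-benzyl-2-oxo-1,3-oxazolidin-3-yl]-4-(ArB)-5-oxopentanoate
Conditions: TiCl4, i-Pr2NEt, CH2Cl2, −78 → 0 °C; then 11, 0 °C
Reagents that add atoms: none
Why: Auxiliary-controlled Michael addition of a chelated Z chlorotitanium enolate; the acrylate approaches the enolate face opposite the benzyl group of the (R)-auxiliary, which sets the new centre (the future C3) as R, and the tert-butyl ester resists a second addition and the later borohydride.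

Step 7
Reactants: 12 tert-butyl (4R)-5-[(4R)-4-benzyl-2-oxo-1,3-oxazolidin-3-yl]-4-(ArB)-5-oxopentanoate
Product: 13 tert-butyl (4R)-4-(ArB)-5-hydroxypentanoate
Conditions: LiBH4, MeOH (1 equiv), THF, 0 °C
Reagents that add atoms: none
Why: Reductive cleavage of the N-acyl oxazolidinone; the imide carbonyl is reduced much faster than the tert-butyl ester, the auxiliary is released intact, and the stereocentre ceases to be alpha to a carbonyl.

Step 8
Reactants: 13 tert-butyl (4R)-4-(ArB)-5-hydroxypentanoate
Product: 14 (5R)-5-(ArB)oxan-2-one
Conditions: CSA (10 mol %), toluene, 80 °C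
Reagents that add atoms: none
Why: Acid-catalysed lactonisation of a hydroxy tert-butyl ester with loss of 2-methylpropene and water gives the six-membered lactone; catalytic sulfonic acid in hot aromatic solvent is tolerated by 2,2-dimethylchromenes, and the stereocentre has no pathway for epimerisation.

Step 9
Reactants: 14 (5R)-5-(ArB)oxan-2-one; 15 4,4-dimethoxybutan-2-one
Product: 16 (8R)-8-(ArB)-9-hydroxy-1,1-dimethoxynonane-3,5-dione
Conditions: 15 and LiN(iPr)2 (2.2 equiv each), THF, −78 °C; then 14, −78 → −40 °C; AcOH
Reagents that add atoms: none
Why: Claisen-type acylation of a ketone enolate by a lactone; kinetic deprotonation of 15 takes place at the methyl group, and the diketonate formed on collapse of the tetrahedral intermediate consumes the second equivalent of enolate, which protects the product from further addition; the crude product is carried on without acidic silica to avoid premature cyclodehydration.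

Step 10
Reactants: 16 (8R)-8-(ArB)-9-hydroxy-1,1-dimethoxynonane-3,5-dione; 17 1-bromo-3-methylbut-2-ene
Product: 18 (8R)-8-(ArB)-9-hydroxy-1,1-dimethoxy-4-(3-methylbut-2-enyl)nonane-3,5-dione
Conditions: K2CO3, acetone, 23 °C
Reagents that add atoms: none
Why: C-Alkylation of a 1,3-diketone; carbonate ionises only the central carbon (the future C8), a soft allylic bromide favours carbon over oxygen, and the primary hydroxyl is not deprotonated under these conditions.

Step 11
Reactants: 18 (8R)-8-(ArB)-9-hydroxy-1,1-dimethoxy-4-(3-methylbut-2-enyl)nonane-3,5-dione
Product: 20 (4E)-4-[(5R)-5-(ArB)oxan-2-ylidene]-1,1-dimethoxy-7-methyloct-6-en-3-one, via cyclic hemiketal 19 (not isolated)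
Conditions: PPTS (10 mol %), 4 Å molecular sieves, benzene, 40 °C
Reagents that add atoms: none
Why: Cyclodehydration of a hydroxy 1,3-diketone to a vinylogous ester; the hydroxyl can only form a six-membered hemiketal at the nearer carbonyl, loss of water towards the carbon flanked by the ketone gives the conjugated enol ether, and a pyridinium salt with sieves is too weak to ionise the dimethyl acetal at a useful rate; a double-bond isomer, should it form, enters step 12 through the same dienol ether.

Step 12
Reactants: 20 (4E)-4-[(5R)-5-(ArB)oxan-2-ylidene]-1,1-dimethoxy-7-methyloct-6-en-3-one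
Product: 24 (3R)-3-(ArB)-8-(3-methylbut-2-enyl)chroman-7-ol, via silyl dienol ether 21 (not isolated), via 5-methoxy adduct 22 (not isolated), via aryl trimethylsilyl ether 23 (not isolated)
Conditions: Me3SiOTf (4 equiv), i-Pr2NEt (3.5 equiv), CH2Cl2, −78 → 23 °C; then MeOH, K2CO3 (cat.), 0 °C
Reagents that add atoms: trimethylsilyl trifluoromethanesulfonate, C[Si](C)(C)OS(=O)(=O)C(F)(F)F (its silyl group is found in intermediates 21 and 23 only)
Why: Proposed new method: Me3SiOTf silylates the C7 carbonyl of the vinylogous ester and the amine removes a C4a proton to give silyl dienol ether 21 with a C4a=C8a bond, the excess Me3SiOTf ionises the dimethyl acetal to the C5 oxocarbenium ion, and the dienol ether terminus C4a captures it to form C4a–C5 and, after loss of the silyl group, adduct 22. Renewed silylation at C7, loss of the second methoxy group as Me3SiOMe and loss of the C4a proton aromatise ring A to silyl ether 23, which makes the sequence irreversible, and mild methanolysis frees phenol 24. The closest known reaction types are the one-pot enol silane formation and Mukaiyama addition to dimethyl acetals under a silyl triflate and an amine, vinylogous Mukaiyama additions of silyl dienol ethers to acetals, and the aldol folding of 3,5-dioxo aldehyde equivalents to resorcinols; a lactone-derived alkylidene oxane as the dienol ether partner goes beyond these. Ring A closes in the 6-(enolendo)-exo-trig mode; if the acetal first collapses to the 5-methoxy enone, the same C4a–C5 bond can still form by conjugate addition of the dienol ether or by six-electron electrocyclisation of the derived triene, so both branches should lead to 24. No stereocentre is created, because the transient centres at C4a and C5 are erased on aromatisation and C3 is remote from every enolisable position. The selectivity needed is bond formation through C4a and not through C8 or oxygen, and ring size secures it because only C4a gives a six-membered ring, while the preformed dienol ether is far more nucleophilic than the prenyl double bond that could otherwise trap the cation. The amine buffer keeps strong protic acid out of the flask, so the chromene, the prenyl group and the new ortho-prenyl phenol (masked as 23 until work-up) should survive.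

Step 13
Reactants: 24 (3R)-3-(ArB)-8-(3-methylbut-2-enyl)chroman-7-ol
Product: 25 (3R)-3-(5-hydroxy-2,2-dimethyl-2H-chromen-6-yl)-8-(3-methylbut-2-enyl)chroman-7-ol
Conditions: Bu4NF, THF, 0 °C; aq NH4Cl
Reagents that add atoms: none
Why: Fluoride cleavage of the aryl silyl ether; neither alkene, the ortho-prenyl phenol nor the C3 centre is affected, and the work-up is buffered and oxygen-free to protect the two phenols.

## Compound list

ArB = 2,2-dimethyl-5-(triisopropylsilyloxy)-2H-chromen-6-yl

1 | 2,4-dihydroxybenzaldehyde | O=Cc1ccc(O)cc1O | starting material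
2 | 3-methylbut-2-enal | CC(C)=CC=O | starting material
3 | 5-hydroxy-2,2-dimethyl-2H-chromene-6-carbaldehyde | O=Cc1ccc2OC(C)(C)C=Cc2c1O | intermediate
4 | 2,2-dimethyl-5-(triisopropylsilyloxy)-2H-chromene-6-carbaldehyde | O=Cc1ccc2OC(C)(C)C=Cc2c1O[Si](C(C)C)(C(C)C)C(C)C | intermediate
5 | 6-(2-methoxyethenyl)-2,2-dimethyl-5-(triisopropylsilyloxy)-2H-chromene (E/Z mixture, not isolated) | COC=Cc1ccc2OC(C)(C)C=Cc2c1O[Si](C(C)C)(C(C)C)C(C)C | intermediate
6 | 2-(ArB)acetaldehyde | O=CCc1ccc2OC(C)(C)C=Cc2c1O[Si](C(C)C)(C(C)C)C(C)C | intermediate
7 | 2-(ArB)acetic acid | OC(=O)Cc1ccc2OC(C)(C)C=Cc2c1O[Si](C(C)C)(C(C)C)C(C)C | intermediate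
8 | (4R)-4-benzyl-1,3-oxazolidin-2-one | O=C1N[C@H](Cc2ccccc2)CO1 | starting material
9 | 2-(ArB)acetic 2,2-dimethylpropanoic anhydride (not isolated) | CC(C)(C)C(=O)OC(=O)Cc1ccc2OC(C)(C)C=Cc2c1O[Si](C(C)C)(C(C)C)C(C)C | intermediate
10 | (4R)-4-benzyl-3-[2-(ArB)acetyl]-1,3-oxazolidin-2-one | O=C(Cc1ccc2OC(C)(C)C=Cc2c1O[Si](C(C)C)(C(C)C)C(C)C)N1[C@H](Cc2ccccc2)COC1=O | intermediate
11 | tert-butyl prop-2-enoate | C=CC(=O)OC(C)(C)C | starting material
12 | tert-butyl (4R)-5-[(4R)-4-benzyl-2-oxo-1,3-oxazolidin-3-yl]-4-(ArB)-5-oxopentanoate | CC(C)(C)OC(=O)CC[C@H](c1ccc2OC(C)(C)C=Cc2c1O[Si](C(C)C)(C(C)C)C(C)C)C(=O)N1[C@H](Cc2ccccc2)COC1=O | intermediate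
13 | tert-butyl (4R)-4-(ArB)-5-hydroxypentanoate | CC(C)(C)OC(=O)CC[C@H](c1ccc2OC(C)(C)C=Cc2c1O[Si](C(C)C)(C(C)C)C(C)C)CO | intermediate
14 | (5R)-5-(ArB)oxan-2-one | O=C1CC[C@H](c2ccc3OC(C)(C)C=Cc3c2O[Si](C(C)C)(C(C)C)C(C)C)CO1 | intermediate
15 | 4,4-dimethoxybutan-2-one | COC(OC)CC(C)=O | starting material
16 | (8R)-8-(ArB)-9-hydroxy-1,1-dimethoxynonane-3,5-dione | COC(OC)CC(=O)CC(=O)CC[C@H](c1ccc2OC(C)(C)C=Cc2c1O[Si](C(C)C)(C(C)C)C(C)C)CO | intermediate
17 | 1-bromo-3-methylbut-2-ene (prenyl bromide) | CC(C)=CCBr | starting material
18 | (8R)-8-(ArB)-9-hydroxy-1,1-dimethoxy-4-(3-methylbut-2-enyl)nonane-3,5-dione (mixture at C4) | COC(OC)CC(=O)C(CC=C(C)C)C(=O)CC[C@H](c1ccc2OC(C)(C)C=Cc2c1O[Si](C(C)C)(C(C)C)C(C)C)CO | intermediate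
19 | 4-[(5R)-5-(ArB)-2-hydroxyoxan-2-yl]-1,1-dimethoxy-7-methyloct-6-en-3-one (mixture at ring C2 and chain C4, not isolated) | COC(OC)CC(=O)C(CC=C(C)C)C1(O)CC[C@H](c2ccc3OC(C)(C)C=Cc3c2O[Si](C(C)C)(C(C)C)C(C)C)CO1 | intermediate
20 | (4E)-4-[(5R)-5-(ArB)oxan-2-ylidene]-1,1-dimethoxy-7-methyloct-6-en-3-one | COC(OC)CC(=O)/C(CC=C(C)C)=C1\CC[C@H](c2ccc3OC(C)(C)C=Cc3c2O[Si](C(C)C)(C(C)C)C(C)C)CO1 | intermediate
21 | {[4-[(3R)-3-(ArB)-3,4-dihydro-2H-pyran-6-yl]-1,1-dimethoxy-7-methylocta-3,6-dien-3-yl]oxy}trimethylsilane (enol ether geometry not fixed, not isolated) | COC(OC)CC(O[Si](C)(C)C)=C(CC=C(C)C)C1=CC[C@H](c2ccc3OC(C)(C)C=Cc3c2O[Si](C(C)C)(C(C)C)C(C)C)CO1 | intermediate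
22 | (3R)-3-(ArB)-5-methoxy-8-(3-methylbut-2-enyl)-2,3,4,4a,5,6-hexahydro-7H-chromen-7-one (mixture at C4a and C5, not isolated) | COC1CC(=O)C(CC=C(C)C)=C2OC[C@@H](c3ccc4OC(C)(C)C=Cc4c3O[Si](C(C)C)(C(C)C)C(C)C)CC12 | intermediate
23 | {[(3R)-3-(ArB)-8-(3-methylbut-2-enyl)chroman-7-yl]oxy}trimethylsilane (not isolated) | CC(C)=CCc1c(O[Si](C)(C)C)ccc2c1OC[C@@H](c1ccc3OC(C)(C)C=Cc3c1O[Si](C(C)C)(C(C)C)C(C)C)C2 | intermediate
24 | (3R)-3-(ArB)-8-(3-methylbut-2-enyl)chroman-7-ol | CC(C)=CCc1c(O)ccc2c1OC[C@@H](c1ccc3OC(C)(C)C=Cc3c1O[Si](C(C)C)(C(C)C)C(C)C)C2 | intermediate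
25 | (3R)-3-(5-hydroxy-2,2-dimethyl-2H-chromen-6-yl)-8-(3-methylbut-2-enyl)chroman-7-ol | CC(C)=CCc1c(O)ccc2c1OC[C@@H](c1ccc3c(c1O)C=CC(C)(C)O3)C2 | target

## Step count and least certain steps

Total step count: 13. Longest linear sequence: 13 steps (1 to 25).

Step 12 (key step, the one step beyond known chemistry).
- What may go wrong: the acetal may collapse to the 5-methoxy enone and the sequence stall there without C4a–C5 bond formation; the C5 cation may be trapped by the prenyl double bond in a Prins-type closure; a four-electron closure between C5 and C8a may compete; or the new C7 oxygen may add to the prenyl group if protic acid builds up during work-up.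
- Fallback (known chemistry; ring A is brought in as a finished arene and ring C is closed by etherification): it sets out from imide 10 and returns to the route at 24. 1,3-Bis(methoxymethoxy)benzene F1 is lithiated between its two oxygens (n-BuLi, THF, 0 °C) and alkylated with 17 to give 1,3-bis(methoxymethoxy)-2-(3-methylbut-2-enyl)benzene F2. A second ortho-lithiation (n-BuLi, TMEDA) and trapping with paraformaldehyde give [2,4-bis(methoxymethoxy)-3-(3-methylbut-2-enyl)phenyl]methanol F3, which CBr4 and PPh3 convert into 1-(bromomethyl)-2,4-bis(methoxymethoxy)-3-(3-methylbut-2-enyl)benzene F4. The sodium enolate of 10 (NaN(SiMe3)2, THF, −78 °C) is alkylated by F4 on the face away from the benzyl group, which should give (4R)-4-benzyl-3-{(2R)-3-[2,4-bis(methoxymethoxy)-3-(3-methylbut-2-enyl)phenyl]-2-(ArB)propanoyl}-1,3-oxazolidin-2-one F5 with the same sense at the new centre as in 12. LiBH4 releases 8 and gives (2R)-3-[2,4-bis(methoxymethoxy)-3-(3-methylbut-2-enyl)phenyl]-2-(ArB)propan-1-ol F6. HCl in methanol at 23 °C removes both methoxymethyl groups to give 4-[(2R)-2-(ArB)-3-hydroxypropyl]-2-(3-methylbut-2-enyl)benzene-1,3-diol F7. PPh3 with diisopropyl azodicarboxylate then closes O1–C2 through the phenol ortho to the benzylic carbon (Mitsunobu etherification), which gives 24.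

Step 11 (cyclodehydration).
- What may go wrong: ionisation of the acetal before the hemiketal loses water, followed by attack of the C8a enol oxygen on C5 and formation of a pyranone; or incomplete dehydration to the crowded tetrasubstituted enol ether.
- Fallback: from 18 directly to 20 by Mitsunobu cyclisation (PPh3, diisopropyl azodicarboxylate, THF, 0 °C). The 2-substituted 1,3-diketone is acidic enough to be the pronucleophile, and its C8a enolate oxygen displaces the activated primary hydroxyl, so the ring closes at O1–C2 instead of O1–C8a and no acid comes near the acetal. No new compound is made on the way.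

Step 10 (prenylation).
- What may go wrong: alkylation on oxygen instead of carbon, a second alkylation at C8, or retro-Claisen cleavage started by the free hydroxyl.
- Fallback: from 16 to 18 by allylic alkylation under zerovalent palladium catalysis (Tsuji–Trost reaction) with methyl 3-methylbut-2-enyl carbonate F8 and Pd(PPh3)4 in THF at 23 °C. The medium is neutral, the soft diketonate attacks the unsubstituted terminus of the allyl complex to give the linear prenyl product, and O-alkylation is reversible under these conditions.

Step 6 (Michael addition).
- What may go wrong: Lewis-acid-induced ionisation or oligomerisation of the chromene, a second acrylate addition, or poor facial selectivity with the bulky ortho-silyloxy aryl group.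
- Fallback: it sets out from 10 and returns at lactone 14 by enolate alkylation instead of conjugate addition. The sodium enolate of 10 (NaN(SiMe3)2, THF, −78 °C) is alkylated with allyl iodide to give (4R)-4-benzyl-3-[(2R)-2-(ArB)pent-4-enoyl]-1,3-oxazolidin-2-one F9. LiBH4 gives (2R)-2-(ArB)pent-4-en-1-ol F10. 9-BBN followed by NaBO3 hydroborates the terminal alkene in preference to the chromene double bond and gives (2R)-2-(ArB)pentane-1,5-diol F11. TEMPO with PhI(OAc)2 oxidises the unhindered terminal alcohol first and then the derived lactol, which gives 14.

## Further compounds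

F1 | step 12 | 1,3-bis(methoxymethoxy)benzene | COCOc1cccc(OCOC)c1
F2 | step 12 | 1,3-bis(methoxymethoxy)-2-(3-methylbut-2-enyl)benzene | COCOc1cccc(OCOC)c1CC=C(C)C
F3 | step 12 | [2,4-bis(methoxymethoxy)-3-(3-methylbut-2-enyl)phenyl]methanol | COCOc1ccc(CO)c(OCOC)c1CC=C(C)C
F4 | step 12 | 1-(bromomethyl)-2,4-bis(methoxymethoxy)-3-(3-methylbut-2-enyl)benzene | COCOc1ccc(CBr)c(OCOC)c1CC=C(C)C
F5 | step 12 | (4R)-4-benzyl-3-{(2R)-3-[2,4-bis(methoxymethoxy)-3-(3-methylbut-2-enyl)phenyl]-2-(ArB)propanoyl}-1,3-oxazolidin-2-one | COCOc1ccc(C[C@H](c2ccc3OC(C)(C)C=Cc3c2O[Si](C(C)C)(C(C)C)C(C)C)C(=O)N2[C@H](Cc3ccccc3)COC2=O)c(OCOC)c1CC=C(C)C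
F6 | step 12 | (2R)-3-[2,4-bis(methoxymethoxy)-3-(3-methylbut-2-enyl)phenyl]-2-(ArB)propan-1-ol | COCOc1ccc(C[C@H](c2ccc3OC(C)(C)C=Cc3c2O[Si](C(C)C)(C(C)C)C(C)C)CO)c(OCOC)c1CC=C(C)C
F7 | step 12 | 4-[(2R)-2-(ArB)-3-hydroxypropyl]-2-(3-methylbut-2-enyl)benzene-1,3-diol | Oc1ccc(C[C@H](c2ccc3OC(C)(C)C=Cc3c2O[Si](C(C)C)(C(C)C)C(C)C)CO)c(O)c1CC=C(C)C
F0 | step 11 | none | none
F8 | step 10 | methyl 3-methylbut-2-enyl carbonate | COC(=O)OCC=C(C)C
F9 | step 6 | (4R)-4-benzyl-3-[(2R)-2-(ArB)pent-4-enoyl]-1,3-oxazolidin-2-one | C=CC[C@H](c1ccc2OC(C)(C)C=Cc2c1O[Si](C(C)C)(C(C)C)C(C)C)C(=O)N1[C@H](Cc2ccccc2)COC1=O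
F10 | step 6 | (2R)-2-(ArB)pent-4-en-1-ol | C=CC[C@H](c1ccc2OC(C)(C)C=Cc2c1O[Si](C(C)C)(C(C)C)C(C)C)CO
F11 | step 6 | (2R)-2-(ArB)pentane-1,5-diol | OCCC[C@H](c1ccc2OC(C)(C)C=Cc2c1O[Si](C(C)C)(C(C)C)C(C)C)CO
A1 | alternative 1 | 2-[5-(methoxymethoxy)-2,2-dimethyl-2H-chromen-6-yl]acetaldehyde | O=CCc1ccc2OC(C)(C)C=Cc2c1OCOC
A2 | alternative 1 | 3-(methoxymethoxy)-2-(3-methylbut-2-enyl)-6-[(phenylsulfonyl)methyl]phenol | COCOc1ccc(CS(=O)(=O)c2ccccc2)c(O)c1CC=C(C)C
A3 | alternative 1 | (3R)-7-(methoxymethoxy)-3-[5-(methoxymethoxy)-2,2-dimethyl-2H-chromen-6-yl]-8-(3-methylbut-2-enyl)chroman-2-ol (anomers at C2) | CC(C)=CCc1c(OCOC)ccc2c1OC(O)[C@@H](c1ccc3OC(C)(C)C=Cc3c1OCOC)C2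
A4 | alternative 2 | 3-(methoxymethoxy)-6-({3-[5-(methoxymethoxy)-2,2-dimethyl-2H-chromen-6-yl]oxetan-3-yl}methyl)-2-(3-methylbut-2-enyl)phenol | COCOc1ccc(CC2(c3ccc4OC(C)(C)C=Cc4c3OCOC)COC2)c(O)c1CC=C(C)C
A5 | alternative 2 | [(3R)-7-(methoxymethoxy)-3-[5-(methoxymethoxy)-2,2-dimethyl-2H-chromen-6-yl]-8-(3-methylbut-2-enyl)chroman-3-yl]methanol | CC(C)=CCc1c(OCOC)ccc2c1OC[C@@](CO)(c1ccc3OC(C)(C)C=Cc3c1OCOC)C2
A6 | alternative 3 | (6R)-6-[5-(tert-butyldimethylsilyloxy)-2,2-dimethyl-2H-chromen-6-yl]-4-diazo-7-[(5-methylhex-4-en-1-yn-1-yl)oxy]hept-1-en-3-one | C=CC(=O)C(=[N+]=[N-])C[C@H](c1ccc2OC(C)(C)C=Cc2c1O[Si](C)(C)C(C)(C)C)COC#CCC=C(C)C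
A7 | alternative 3 | (3R)-3-[5-(tert-butyldimethylsilyloxy)-2,2-dimethyl-2H-chromen-6-yl]-8-(3-methylbut-2-enyl)chroman-7-ol | CC(C)=CCc1c(O)ccc2c1OC[C@@H](c1ccc3OC(C)(C)C=Cc3c1O[Si](C)(C)C(C)(C)C)C2
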